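**Strategy.** Numbering follows guaianes (C1/C5 ring fusion, C4 quaternary, C7 isopropenyl, C10 carbinol, C1′ benzylic). The route rests on cutting C9–C10 together with C1–C5. The seven-membered ring C1–C10–C9–C8–C7–C6–C5 is read as a five-carbon vinylcyclopropane unit (C5–C9) plus a two-carbon allene unit (C1, C10), and the tether C2–C3–C4 completes the cyclopentane. One rhodium-catalysed intramolecular (5+2) cycloaddition of an acyclic allene–vinylcyclopropane closes both rings, C9–C10 forming in the ring-closing reductive elimination, and sets C5 from the C4 quaternary centre. The precursor already carries the aryl–isobutyl side chain, built from 5,7-dimethoxycoumarin by asymmetric conjugate addition and lactone alkylations.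

Key step: step 12

Remark: compounds 1, 4, 11 and 12 are taken as commercial. Bicyclic compounds are named as bicyclo[5.3.0]decanes with the guaiane locants defined above.

Step 1
Reactants: 1 5,7-dimethoxycoumarin
Product: 2 (4R)-5,7-dimethoxy-4-(2-methylpropyl)-3,4-dihydro-2H-chromen-2-one
Conditions: i-BuMgBr (1.5 equiv), CuBr·SMe2 (5 mol %), (R)-1-[(SP)-2-(diphenylphosphino)ferrocenyl]ethyldicyclohexylphosphine (6 mol %; or its enantiomer, whichever gives 4R), CH2Cl2, −72 °C; MeOH, aqueous work-up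
Reagents that add atoms: isobutylmagnesium bromide, CC(C)C[Mg]Br
Why: Copper-catalysed asymmetric conjugate addition of a Grignard reagent to the coumarin C3–C4 double bond; the chiral ferrocenyl diphosphine–copper complex selects the enantioface, so lactone C4 (later C1′, with aryl and isobutyl in place) should be set as R.

Step 2
Reactants: 2 (4R)-4-isobutyl lactone
Product: 3 (3R,4R)-5,7-dimethoxy-3-methyl-4-(2-methylpropyl)-3,4-dihydro-2H-chromen-2-one (3,4-trans)
Conditions: LiN(SiMe3)2 (1.1 equiv), THF, −78 °C; MeI, −78 → −40 °C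
Reagents that add atoms: iodomethane, CI
Why: Lactone enolate alkylation, kept cold so that the aryl ester enolate does not open to a ketene; methyl should enter trans to the 4-isobutyl group, and this centre is made planar again in step 5.

Step 3
Reactants: 4 but-3-yn-1-ol
Product: 5 penta-3,4-dien-1-ol
Conditions: (CH2O)n, CuI (0.5 equiv), Cy2NH, dioxane, reflux
Reagents that add atoms: formaldehyde (as paraformaldehyde), C=O
Why: Crabbé homologation: Mannich-type propargylamine formation followed by copper-mediated 1,5-hydride shift and loss of imine turns the terminal alkyne into the terminal allene, and the free alcohol is tolerated.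

Step 4
Reactants: 5 penta-3,4-dien-1-ol
Product: 6 5-iodopenta-1,2-diene
Conditions: I2, PPh3, imidazole, CH2Cl2, 0 °C → rt
Reagents that add atoms: iodine, II
Why: Appel-type iodination (SN2 displacement of the alkoxyphosphonium at the primary carbon) leaves the allene untouched.

Step 5
Reactants: 3 (3R,4R)-3-methyl lactone; 6 5-iodopenta-1,2-diene
Product: 7 (3R,4S)-5,7-dimethoxy-3-methyl-4-(2-methylpropyl)-3-(penta-3,4-dien-1-yl)-3,4-dihydro-2H-chromen-2-one (pentadienyl trans to isobutyl)
Conditions: KN(SiMe3)2 (1.2 equiv), THF/DMPU, −78 °C; then 6 (2 equiv), −78 → −30 °C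
Reagents that add atoms: none
Why: Alkylation of the tetrasubstituted lactone enolate; the 4-isobutyl group is pushed pseudo-axial by the peri 5-methoxy group and by A(1,2) strain and shields one face, so the chain should enter trans to it and set the quaternary centre (later C4).

Step 6
Reactants: 7 quaternary lactone
Product: 8 (2R)-2-[(1R)-1-(2-hydroxy-4,6-dimethoxyphenyl)-3-methylbutyl]-2-methylhepta-5,6-dien-1-ol
Conditions: LiAlH4, THF, 0 °C; aqueous work-up
Reagents that add atoms: none
Why: Hydride reduction of the aryl lactone to primary alcohol and phenol; the isolated allene is inert to LiAlH4 and no stereocentre is touched.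

Step 7
Reactants: 8 phenol diol
Product: 9 (2R)-2-methyl-2-[(1R)-3-methyl-1-(2,4,6-trimethoxyphenyl)butyl]hepta-5,6-dien-1-ol
Conditions: MeI, K2CO3, DMF, rt
Reagents that add atoms: iodomethane, CI
Why: Williamson methylation; carbonate deprotonates only the phenol, so the neopentyl primary alcohol stays free.

Step 8
Reactants: 9 primary alcohol
Product: 10 (2R)-2-methyl-2-[(1S)-3-methyl-1-(2,4,6-trimethoxyphenyl)butyl]hepta-5,6-dienal (the descriptor at the benzylic carbon changes by priority only)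
Conditions: Dess–Martin periodinane, CH2Cl2, 0 °C → rt
Reagents that add atoms: none
Why: Dess–Martin oxidation to an aldehyde that has no α-hydrogen, so it cannot epimerise or enolise in the next step.

Step 9
Reactants: 11 1-(hydroxymethyl)cyclopropane-1-carbonitrile; 12 1-phenyl-1H-tetrazole-5-thiol
Product: 13 1-{[(1-phenyl-1H-tetrazol-5-yl)sulfanyl]methyl}cyclopropane-1-carbonitrile
Conditions: PPh3, DIAD, THF, 0 °C → rt
Reagents that add atoms: none
Why: Mitsunobu thioetherification: the acidic tetrazolethiol is S-alkylated at the unhindered cyclopropylmethyl carbon.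

Step 10
Reactants: 13 sulfide
Product: 14 1-{[(1-phenyl-1H-tetrazol-5-yl)sulfonyl]methyl}cyclopropane-1-carbonitrile
Conditions: H2O2 (30 %), (NH4)6Mo7O24·4H2O (10 mol %), EtOH, 0 °C → rt
Reagents that add atoms: hydrogen peroxide, OO
Why: Molybdate-catalysed peroxide oxidation of sulfide to sulfone; the nitrile is inert.

Step 11
Reactants: 10 aldehyde; 14 tetrazolyl sulfone
Product: 15 1-{(1E,3S)-3-methyl-3-[(1R)-3-methyl-1-(2,4,6-trimethoxyphenyl)butyl]octa-1,6,7-trien-1-yl}cyclopropane-1-carbonitrile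
Conditions: KN(SiMe3)2 (1.4 equiv) added to 10 and 14 (1.3 equiv), DME, −60 °C → rt
Reagents that add atoms: none
Why: Julia–Kocienski olefination: the sulfonyl carbanion adds to the non-enolisable aldehyde, and Smiles rearrangement with loss of SO2 and tetrazolate should give the E-alkene, favoured by the potassium counter-ion in DME and by the two bulky termini.

Step 12
Reactants: 15 allene–vinylcyclopropane
Product: 16 (1S,4S,5S)-7-cyano-4-methyl-10-methylidene-4-[(1R)-3-methyl-1-(2,4,6-trimethoxyphenyl)butyl]bicyclo[5.3.0]dec-6-ene (cis-fused)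
Conditions: [Rh(CO)2Cl]2 (5 mol %), toluene (0.01 M), 100 °C
Reagents that add atoms: none
Why: Monovalent rhodium binds the vinylcyclopropane and cleaves the C7–C9 cyclopropane bond to a π-allyl (C5–C7)/σ-alkyl (C9) rhodacycle of trivalent rhodium; the internal allene π-bond (C1=C10) inserts at the allyl terminus C5 to form C1–C5, and reductive elimination then forms C9–C10. The closest known reaction type is the rhodium-catalysed intramolecular (5+2) cycloaddition of allene-tethered vinylcyclopropanes. The cyclopentane closes by insertion through the three-atom tether (5-exo mode), and the seven-membered ring closes by C(sp3)–C(sp2) reductive elimination from the eight-membered rhodacycle, leaving the nitrile on C7 of the new C6=C7 bond and C10 as an exocyclic methylidene. C5 is controlled by the C4 quaternary centre: in the forming cyclopentane the new C5–C6 bond should lie anti to the bulky 1-aryl-3-methylbutyl group and syn to methyl. C1 is set cis to H-5 because the allene inserts suprafacially on the rhodium-bound face, and this cis fusion is corrected in step 13. The step needs chemoselectivity for the internal over the terminal allene π-bond, which the tether length secures by allowing only a five-membered ring, and high dilution to keep allene oligomerisation down.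

Step 13
Reactants: 16 cis-fused cycloadduct
Product: 18 (1R,4S,5S)-7-cyano-4-methyl-4-[(1R)-3-methyl-1-(2,4,6-trimethoxyphenyl)butyl]bicyclo[5.3.0]dec-6-en-10-one (trans-fused), via cis-fused ketone 17 (not isolated)
Conditions: OsO4 (2 mol %), NaIO4 (4 equiv), 2,6-lutidine, dioxane/H2O 3:1, rt; extractive work-up; then DBU (0.5 equiv), CH2Cl2, rt
Reagents that add atoms: sodium periodate (oxygen relayed through OsO4), [Na+].[O-]I(=O)(=O)=O
Why: Lemieux–Johnson cleavage is selective for the electron-rich 1,1-disubstituted alkene over the electron-poor alkenyl nitrile; DBU then equilibrates C1 through the enolate to the trans-fused ketone, expected to be favoured because both fusion bonds become pseudo-equatorial on the seven-membered ring.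

Step 14
Reactants: 18 trans-fused ketone
Product: 19 (1R,4S,5S,10R)-7-cyano-10-hydroxy-4,10-dimethyl-4-[(1R)-3-methyl-1-(2,4,6-trimethoxyphenyl)butyl]bicyclo[5.3.0]dec-6-ene (10-OH cis to H-1)
Conditions: MeAl(OAr)2 (MAD, Ar = 2,6-di-tert-butyl-4-methylphenyl; 3 equiv), toluene, −78 °C; MeLi (3 equiv), Et2O, −78 °C; aqueous work-up
Reagents that add atoms: methyllithium, C[Li]
Why: Lewis-acid-mediated carbonyl methylation: the bulky aluminium aryloxide sits on the less hindered face of the ketone (the face of axial H-1), so methyl should be delivered axially from the opposite face and leave the equatorial hydroxyl cis to H-1; the nitrile does not react at −78 °C.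

Step 15
Reactants: 19 tertiary alcohol nitrile
Product: 21 (1R,4S,5S,10R)-7-acetyl-10-hydroxy-4,10-dimethyl-4-[(1R)-3-methyl-1-(2,4,6-trimethoxyphenyl)butyl]bicyclo[5.3.0]dec-6-ene, via ketimine 20 (not isolated)
Conditions: MeLi (4 equiv), Et2O, −78 → 0 °C; then aq. AcOH, THF, rt
Reagents that add atoms: methyllithium, C[Li]; water, O
Why: Organolithium 1,2-addition to the nitrile (conjugate addition is disfavoured at the hindered β-carbon C6) and hydrolysis of the ketimine give the methyl ketone; no stereocentre is affected.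

Step 16
Reactants: 21 enone
Product: 22 (1R,4S,5S,10R)-7-acetyl-4-[(1R)-1-(3,5-dibromo-2,4,6-trimethoxyphenyl)-3-methylbutyl]-10-hydroxy-4,10-dimethylbicyclo[5.3.0]dec-6-ene
Conditions: NBS (2.1 equiv), MeCN, 0 °C
Reagents that add atoms: N-bromosuccinimide, O=C1CCC(=O)N1Br
Why: Electrophilic aromatic bromination at the two ring positions flanked by methoxy groups, far faster than any reaction of the deactivated enone alkene; it is done here because no electron-rich alkene is present.

Step 17
Reactants: 22 dibromo enone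
Product: 23 (1R,4S,5S,7R,10R)-7-acetyl-4-[(1R)-1-(3,5-dibromo-2,4,6-trimethoxyphenyl)-3-methylbutyl]-4,10-dimethylbicyclo[5.3.0]decan-10-ol
Conditions: H2 (1 atm), [Ir(cod)(PCy3)(py)]PF6 (10 mol %), CH2Cl2, rt
Reagents that add atoms: none
Why: Hydroxyl-directed homogeneous hydrogenation: the cationic iridium complex binds the 10-OH and should deliver H2 to the same face of C6=C7, so H-7 ends cis to the hydroxyl and the acetyl group trans (7R); aryl bromides are inert.

Step 18
Reactants: 23 methyl ketone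
Product: 24 (1R,4S,5S,7R,10R)-4-[(1R)-1-(3,5-dibromo-2,4,6-trimethoxyphenyl)-3-methylbutyl]-4,10-dimethyl-7-(prop-1-en-2-yl)bicyclo[5.3.0]decan-10-ol
Conditions: Ph3PCH3Br (4 equiv), KOt-Bu (3.8 equiv), THF, 0 °C → rt
Reagents that add atoms: methylidenetriphenylphosphorane (from methyltriphenylphosphonium bromide), C=P(c1ccccc1)(c1ccccc1)c1ccccc1
Why: Wittig methylenation of the methyl ketone gives the isopropenyl group; short exposure at low temperature should limit epimerisation at C7.

Step 19
Reactants: 24 dibromide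
Product: 25 5-[(1R)-1-[(1R,4S,5S,7R,10R)-10-hydroxy-4,10-dimethyl-7-(prop-1-en-2-yl)bicyclo[5.3.0]dec-4-yl]-3-methylbutyl]-2,4,6-trimethoxybenzene-1,3-dicarbaldehyde
Conditions: t-BuLi (5.5 equiv), THF, −78 °C; DMF, −78 → 0 °C; aqueous work-up
Reagents that add atoms: N,N-dimethylformamide, CN(C)C=O
Why: Alkoxide formation, then double bromine–lithium exchange (each aryllithium stabilised by two flanking methoxy groups) and formylation with DMF.

Step 20
Reactants: 25 dialdehyde trimethyl ether
Product: 26 5-[(1R)-1-[(1R,4S,5S,7R,10R)-10-hydroxy-4,10-dimethyl-7-(prop-1-en-2-yl)bicyclo[5.3.0]dec-4-yl]-3-methylbutyl]-2,4,6-trihydroxybenzene-1,3-dicarbaldehyde (target)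
Conditions: n-PrSLi (10 equiv, from n-PrSH and n-BuLi), HMPA, 120 °C; then dilute aq. HCl to pH 4
Reagents that add atoms: none
Why: Thiolate SN2 demethylation: every methoxy group is ortho to a formyl group, so each aryloxide is a good leaving group, and the basic conditions should spare the tertiary alcohol and the isopropenyl group.

**Compound list**

1 | 5,7-dimethoxycoumarin | O=c1ccc2c(OC)cc(OC)cc2o1 | starting material
2 | (4R)-5,7-dimethoxy-4-(2-methylpropyl)-3,4-dihydro-2H-chromen-2-one | O=C1C[C@@H](CC(C)C)c2c(OC)cc(OC)cc2O1 | intermediate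
3 | (3R,4R)-5,7-dimethoxy-3-methyl-4-(2-methylpropyl)-3,4-dihydro-2H-chromen-2-one | C[C@@H]1[C@@H](CC(C)C)c2c(OC)cc(OC)cc2OC1=O | intermediate
4 | but-3-yn-1-ol | OCCC#C | starting material
5 | penta-3,4-dien-1-ol | OCCC=C=C | intermediate
6 | 5-iodopenta-1,2-diene | ICCC=C=C | intermediate
7 | (3R,4S)-5,7-dimethoxy-3-methyl-4-(2-methylpropyl)-3-(penta-3,4-dien-1-yl)-3,4-dihydro-2H-chromen-2-one | C=C=CCC[C@]1(C)[C@@H](CC(C)C)c2c(OC)cc(OC)cc2OC1=O | intermediate
8 | (2R)-2-[(1R)-1-(2-hydroxy-4,6-dimethoxyphenyl)-3-methylbutyl]-2-methylhepta-5,6-dien-1-ol | C=C=CCC[C@](C)([C@@H](CC(C)C)c1c(OC)cc(OC)cc1O)CO | intermediate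
9 | (2R)-2-methyl-2-[(1R)-3-methyl-1-(2,4,6-trimethoxyphenyl)butyl]hepta-5,6-dien-1-ol | C=C=CCC[C@](C)([C@@H](CC(C)C)c1c(OC)cc(OC)cc1OC)CO | intermediate
10 | (2R)-2-methyl-2-[(1S)-3-methyl-1-(2,4,6-trimethoxyphenyl)butyl]hepta-5,6-dienal | C=C=CCC[C@](C)([C@@H](CC(C)C)c1c(OC)cc(OC)cc1OC)C=O | intermediate
11 | 1-(hydroxymethyl)cyclopropane-1-carbonitrile | N#CC1(CO)CC1 | starting material
12 | 1-phenyl-1H-tetrazole-5-thiol | Sc1nnnn1-c1ccccc1 | starting material
13 | 1-{[(1-phenyl-1H-tetrazol-5-yl)sulfanyl]methyl}cyclopropane-1-carbonitrile | N#CC1(CSc2nnnn2-c2ccccc2)CC1 | intermediate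
14 | 1-{[(1-phenyl-1H-tetrazol-5-yl)sulfonyl]methyl}cyclopropane-1-carbonitrile | N#CC1(CS(=O)(=O)c2nnnn2-c2ccccc2)CC1 | intermediate
15 | 1-{(1E,3S)-3-methyl-3-[(1R)-3-methyl-1-(2,4,6-trimethoxyphenyl)butyl]octa-1,6,7-trien-1-yl}cyclopropane-1-carbonitrile | C=C=CCC[C@](C)([C@@H](CC(C)C)c1c(OC)cc(OC)cc1OC)/C=C/C1(C#N)CC1 | intermediate
16 | (1S,4S,5S)-7-cyano-4-methyl-10-methylidene-4-[(1R)-3-methyl-1-(2,4,6-trimethoxyphenyl)butyl]bicyclo[5.3.0]dec-6-ene, cis-fused | N#CC=1CCC(=C)[C@H]2CC[C@](C)([C@@H](CC(C)C)c3c(OC)cc(OC)cc3OC)[C@H]2C=1 | intermediate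
17 | (1S,4S,5S)-7-cyano-4-methyl-4-[(1R)-3-methyl-1-(2,4,6-trimethoxyphenyl)butyl]bicyclo[5.3.0]dec-6-en-10-one, cis-fused | N#CC=1CCC(=O)[C@H]2CC[C@](C)([C@@H](CC(C)C)c3c(OC)cc(OC)cc3OC)[C@H]2C=1 | intermediate
18 | (1R,4S,5S)-7-cyano-4-methyl-4-[(1R)-3-methyl-1-(2,4,6-trimethoxyphenyl)butyl]bicyclo[5.3.0]dec-6-en-10-one, trans-fused | N#CC=1CCC(=O)[C@@H]2CC[C@](C)([C@@H](CC(C)C)c3c(OC)cc(OC)cc3OC)[C@H]2C=1 | intermediate
19 | (1R,4S,5S,10R)-7-cyano-10-hydroxy-4,10-dimethyl-4-[(1R)-3-methyl-1-(2,4,6-trimethoxyphenyl)butyl]bicyclo[5.3.0]dec-6-ene | N#CC=1CC[C@@](C)(O)[C@@H]2CC[C@](C)([C@@H](CC(C)C)c3c(OC)cc(OC)cc3OC)[C@H]2C=1 | intermediate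
20 | N–H ketimine of 21 (7-(1-iminoethyl) compound, same configuration as 19) | CC(=N)C=1CC[C@@](C)(O)[C@@H]2CC[C@](C)([C@@H](CC(C)C)c3c(OC)cc(OC)cc3OC)[C@H]2C=1 | intermediate
21 | (1R,4S,5S,10R)-7-acetyl-10-hydroxy-4,10-dimethyl-4-[(1R)-3-methyl-1-(2,4,6-trimethoxyphenyl)butyl]bicyclo[5.3.0]dec-6-ene | CC(=O)C=1CC[C@@](C)(O)[C@@H]2CC[C@](C)([C@@H](CC(C)C)c3c(OC)cc(OC)cc3OC)[C@H]2C=1 | intermediate
22 | (1R,4S,5S,10R)-7-acetyl-4-[(1R)-1-(3,5-dibromo-2,4,6-trimethoxyphenyl)-3-methylbutyl]-10-hydroxy-4,10-dimethylbicyclo[5.3.0]dec-6-ene | CC(=O)C=1CC[C@@](C)(O)[C@@H]2CC[C@](C)([C@@H](CC(C)C)c3c(OC)c(Br)c(OC)c(Br)c3OC)[C@H]2C=1 | intermediate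
23 | (1R,4S,5S,7R,10R)-7-acetyl-4-[(1R)-1-(3,5-dibromo-2,4,6-trimethoxyphenyl)-3-methylbutyl]-4,10-dimethylbicyclo[5.3.0]decan-10-ol | CC(=O)[C@@H]1CC[C@@](C)(O)[C@@H]2CC[C@](C)([C@@H](CC(C)C)c3c(OC)c(Br)c(OC)c(Br)c3OC)[C@H]2C1 | intermediate
24 | (1R,4S,5S,7R,10R)-4-[(1R)-1-(3,5-dibromo-2,4,6-trimethoxyphenyl)-3-methylbutyl]-4,10-dimethyl-7-(prop-1-en-2-yl)bicyclo[5.3.0]decan-10-ol | C=C(C)[C@@H]1CC[C@@](C)(O)[C@@H]2CC[C@](C)([C@@H](CC(C)C)c3c(OC)c(Br)c(OC)c(Br)c3OC)[C@H]2C1 | intermediate
25 | 5-[(1R)-1-[(1R,4S,5S,7R,10R)-10-hydroxy-4,10-dimethyl-7-(prop-1-en-2-yl)bicyclo[5.3.0]dec-4-yl]-3-methylbutyl]-2,4,6-trimethoxybenzene-1,3-dicarbaldehyde | C=C(C)[C@@H]1CC[C@@](C)(O)[C@@H]2CC[C@](C)([C@@H](CC(C)C)c3c(OC)c(C=O)c(OC)c(C=O)c3OC)[C@H]2C1 | intermediate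
26 | 5-[(1R)-1-[(1R,4S,5S,7R,10R)-10-hydroxy-4,10-dimethyl-7-(prop-1-en-2-yl)bicyclo[5.3.0]dec-4-yl]-3-methylbutyl]-2,4,6-trihydroxybenzene-1,3-dicarbaldehyde | C=C(C)[C@@H]1CC[C@@](C)(O)[C@@H]2CC[C@](C)([C@@H](CC(C)C)c3c(O)c(C=O)c(O)c(C=O)c3O)[C@H]2C1 | target

**Step count.** Total: 20 steps. Longest linear sequence: 16 steps (steps 1, 2, 5–8, 11–20).

**Steps most likely to fail, with fallbacks**

Step 12 (key cycloaddition). The nitrile may bind rhodium, and the acceptor-substituted vinylcyclopropane, flanked by two fully substituted carbons, may open too slowly, so that allene oligomerisation outruns the cycloaddition. The fallback changes the cyclopropane substituent before ring closure from the acceptor nitrile to a donor-type masked acetyl group, the substitution pattern for which this cycloaddition is best established. It sets out from 15. MeLi followed by aqueous AcOH should give the methyl ketone F1, and 1,2-bis(trimethylsilyloxy)ethane with catalytic TMSOTf at −78 °C the dioxolane F2. The same [Rh(CO)2Cl]2 conditions should then give the cis-fused ketal cycloadduct F3. OsO4/NaIO4 should give the cis-fused ketone F4 and DBU the trans-fused ketone F5, although the ketal-bearing ring alkene is less deactivated towards OsO4 than the alkenyl nitrile. MAD/MeLi should give the tertiary alcohol F6, and PPTS in wet acetone unmasks the enone, returning to the route at 21.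

Step 14 (methyl addition at C10). Methyl delivery may occur from the wrong face and give the C10 epimer, or the nitrile may compete. The fallback forms the C–C bond with a small sulfur ylide and then opens the epoxide with hydride. It sets out from 18. Corey–Chaykovsky epoxidation with dimethylsulfonium methylide (Me3SI, KN(SiMe3)2, THF, −10 °C) should add axially under kinetic control and give the spiro-epoxide F7, with oxygen on the face of H-1. LiBEt3H at −78 → 0 °C should open it at the CH2 carbon, faster than it attacks the hindered alkenyl nitrile, and return to the route at 19.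

Step 11 (olefination). The sulfonyl carbanion may add too slowly to the hindered neopentyl aldehyde and self-condense instead, or alkene geometry may be lost. The fallback makes the alkene first and attaches the cyclopropane by cross-coupling. It sets out from 10. Takai olefination (CHI3, CrCl2, THF/dioxane) should give the (E)-vinyl iodide F8. Palladium-catalysed α-alkenylation of lithiated cyclopropanecarbonitrile (LiN(SiMe3)2, Pd2(dba)3, a Xantphos-type ligand, zerovalent palladium as the active species) then forms the C6–C7 bond and returns to the route at 15.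

**Further compounds**

F1 | step 12 | 1-{1-[(1E,3S)-3-methyl-3-[(1R)-3-methyl-1-(2,4,6-trimethoxyphenyl)butyl]octa-1,6,7-trien-1-yl]cyclopropyl}ethan-1-one | C=C=CCC[C@](C)([C@@H](CC(C)C)c1c(OC)cc(OC)cc1OC)/C=C/C1(C(C)=O)CC1
F2 | step 12 | 2-methyl-2-{1-[(1E,3S)-3-methyl-3-[(1R)-3-methyl-1-(2,4,6-trimethoxyphenyl)butyl]octa-1,6,7-trien-1-yl]cyclopropyl}-1,3-dioxolane | C=C=CCC[C@](C)([C@@H](CC(C)C)c1c(OC)cc(OC)cc1OC)/C=C/C1(C2(C)OCCO2)CC1
F3 | step 12 | (1S,4S,5S)-4-methyl-10-methylidene-7-(2-methyl-1,3-dioxolan-2-yl)-4-[(1R)-3-methyl-1-(2,4,6-trimethoxyphenyl)butyl]bicyclo[5.3.0]dec-6-ene, cis-fused | CC1(OCCO1)C=2CCC(=C)[C@H]3CC[C@](C)([C@@H](CC(C)C)c4c(OC)cc(OC)cc4OC)[C@H]3C=2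
F4 | step 12 | (1S,4S,5S)-4-methyl-7-(2-methyl-1,3-dioxolan-2-yl)-4-[(1R)-3-methyl-1-(2,4,6-trimethoxyphenyl)butyl]bicyclo[5.3.0]dec-6-en-10-one, cis-fused | CC1(OCCO1)C=2CCC(=O)[C@H]3CC[C@](C)([C@@H](CC(C)C)c4c(OC)cc(OC)cc4OC)[C@H]3C=2
F5 | step 12 | (1R,4S,5S)-4-methyl-7-(2-methyl-1,3-dioxolan-2-yl)-4-[(1R)-3-methyl-1-(2,4,6-trimethoxyphenyl)butyl]bicyclo[5.3.0]dec-6-en-10-one, trans-fused | CC1(OCCO1)C=2CCC(=O)[C@@H]3CC[C@](C)([C@@H](CC(C)C)c4c(OC)cc(OC)cc4OC)[C@H]3C=2
F6 | step 12 | (1R,4S,5S,10R)-10-hydroxy-4,10-dimethyl-7-(2-methyl-1,3-dioxolan-2-yl)-4-[(1R)-3-methyl-1-(2,4,6-trimethoxyphenyl)butyl]bicyclo[5.3.0]dec-6-ene | CC1(OCCO1)C=2CC[C@@](C)(O)[C@@H]3CC[C@](C)([C@@H](CC(C)C)c4c(OC)cc(OC)cc4OC)[C@H]3C=2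
F7 | step 14 | spiro-epoxide of 18 at C10 (epoxide oxygen on the face of H-1, CH2 on the opposite face; 7-cyano, trans-fused) | N#CC=1CC[C@@]2(OC2)[C@@H]3CC[C@](C)([C@@H](CC(C)C)c4c(OC)cc(OC)cc4OC)[C@H]3C=1
F8 | step 11 | 2-[(1R)-1-[(1E,3R)-1-iodo-3-methylocta-1,6,7-trien-3-yl]-3-methylbutyl]-1,3,5-trimethoxybenzene | C=C=CCC[C@](C)([C@@H](CC(C)C)c1c(OC)cc(OC)cc1OC)/C=C/I
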